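**Retrosynthetic overview**
1. Ring letters: A = methoxy ring of the phenanthrene, B = central phenanthrene ring, C = chlorophenol ring of the phenanthrene, D = chlorophenol ring on the ethano bridge (biaryl to A), E = phenol ring (biaryl to C). Rings A, C, D and E are bought as benzaldehydes.
2. Target ⇐ one hydrogenation of a tris-benzyl macrocycle with a cis CH=CH bridge between rings D and E (alkene saturation plus O-debenzylation).
3. That macrocycle ⇐ twofold McMurry coupling of a linear E–C–A–D tetra-aldehyde: the C9=C10 bond of ring B and the D/E bridge (12-membered ring) close in the same operation.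
4. Tetra-aldehyde ⇐ three-component Pd/norbornene (Catellani) union on the ring C iodide: the C–H next to the iodide is arylated by the D–A aryl bromide, the ipso carbon by the ring E boronate.
5. D–A bromide ⇐ Suzuki coupling (ring D bromide + ring A boronic acid), then bromination. Order of ring formation: B, then the macrocycle, both in the McMurry step.

Assumption: the target SMILES carries no stereodescriptor, so the target is taken as the constitution shown; any atropisomerism of the macrocycle is undefined and the route does not control it.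

**Step 1**
Reactants: 1 2-bromo-3-hydroxybenzaldehyde
Product: 2 2-bromo-6-chloro-3-hydroxybenzaldehyde
Conditions: NCS (1.05 equiv), cat. TsOH, MeCN, 0 °C to rt
Reagents that add atoms: N-chlorosuccinimide, O=C1CCC(=O)N1Cl
Why: Electrophilic aromatic chlorination goes para to the phenol OH (C6), the position 3-hydroxybenzaldehydes halogenate first, in preference to the remaining ortho site C4.

**Step 2**
Reactants: 2 2-bromo-6-chloro-3-hydroxybenzaldehyde
Product: 3 3-(benzyloxy)-2-bromo-6-chlorobenzaldehyde
Conditions: BnBr, K2CO3, DMF, 50 °C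
Reagents that add atoms: benzyl bromide, BrCc1ccccc1
Why: Williamson ether synthesis on the phenoxide masks the ring D phenol so that the later bromination goes to ring A.

**Step 3**
Reactants: 3 3-(benzyloxy)-2-bromo-6-chlorobenzaldehyde; 4 (4-formyl-2-methoxyphenyl)boronic acid
Product: 5 6-(benzyloxy)-3-chloro-2'-methoxy-[1,1'-biphenyl]-2,4'-dicarbaldehyde
Conditions: Pd(PPh3)4 (5 mol%), K2CO3, DME–H2O, 85 °C
Reagents that add atoms: none
Why: Suzuki–Miyaura coupling at the bromide activated by the ortho formyl group forms the D–A biaryl bond, and the aryl chloride does not react with this catalyst.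

**Step 4**
Reactants: 5 6-(benzyloxy)-3-chloro-2'-methoxy-[1,1'-biphenyl]-2,4'-dicarbaldehyde
Product: 6 6-(benzyloxy)-5'-bromo-3-chloro-2'-methoxy-[1,1'-biphenyl]-2,4'-dicarbaldehyde
Conditions: Br2 (1.05 equiv), NaOAc, AcOH, rt
Reagents that add atoms: bromine, BrBr
Why: Electrophilic aromatic bromination goes para to the methoxy group of ring A (ortho to its formyl group), as in the bromination of 3-methoxybenzaldehydes, while ring D offers only a position ortho to its ether and is further deactivated by Cl.

**Step 5**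
Reactants: 7 3-chloro-4-hydroxybenzaldehyde
Product: 8 3-chloro-4-hydroxy-5-iodobenzaldehyde
Conditions: NIS, cat. CF3CO2H, MeCN, rt
Reagents that add atoms: N-iodosuccinimide, O=C1CCC(=O)N1I
Why: Electrophilic aromatic iodination can only go to the one free position ortho to the phenol OH, because the other ortho position carries Cl and the para position carries the formyl group.

**Step 6**
Reactants: 8 3-chloro-4-hydroxy-5-iodobenzaldehyde
Product: 9 4-(benzyloxy)-3-chloro-5-iodobenzaldehyde
Conditions: BnBr, K2CO3, DMF, 50 °C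
Reagents that add atoms: benzyl bromide, BrCc1ccccc1
Why: Williamson ether synthesis gives the ortho-alkoxy aryl iodide needed for the norbornene-relayed coupling and removes the free ortho-iodophenol that would trap norbornene.

**Step 7**
Reactants: 10 3-bromo-4-hydroxybenzaldehyde
Product: 11 4-(benzyloxy)-3-bromobenzaldehyde
Conditions: BnBr, K2CO3, DMF, 50 °C
Reagents that add atoms: benzyl bromide, BrCc1ccccc1
Why: Williamson ether synthesis protects the ring E phenol with the same group as rings C and D.

**Step 8**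
Reactants: 11 4-(benzyloxy)-3-bromobenzaldehyde
Product: 12 4-(benzyloxy)-3-(4,4,5,5-tetramethyl-1,3,2-dioxaborolan-2-yl)benzaldehyde
Conditions: B2pin2, PdCl2(dppf) (3 mol%), KOAc, 1,4-dioxane, 90 °C
Reagents that add atoms: bis(pinacolato)diboron, CC1(C)OB(OC1(C)C)B1OC(C)(C)C(C)(C)O1
Why: Miyaura borylation of the aryl bromide tolerates the aldehyde and gives the ring E nucleophile.

**Step 9**
Reactants: 9 4-(benzyloxy)-3-chloro-5-iodobenzaldehyde; 6 6-(benzyloxy)-5'-bromo-3-chloro-2'-methoxy-[1,1'-biphenyl]-2,4'-dicarbaldehyde; 12 4-(benzyloxy)-3-(4,4,5,5-tetramethyl-1,3,2-dioxaborolan-2-yl)benzaldehyde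
Product: 13 4-(benzyloxy)-3-[2-(benzyloxy)-5-formylphenyl]-2-{5-[6-(benzyloxy)-3-chloro-2-formylphenyl]-2-formyl-4-methoxyphenyl}-5-chlorobenzaldehyde
Conditions: Pd(OAc)2 (10 mol%), P(2-furyl)3 (20 mol%), norbornene (2 equiv), K2CO3, DMF (trace H2O), 105 °C; 9 (1.0 equiv), 6 (1.1 equiv), 12 (1.5 equiv)
Reagents that add atoms: none
Why: Catellani reaction: oxidative addition of the aryl iodide, norbornene insertion and palladacycle formation at the only free C–H ortho to the iodide (C6 of 9), arylation there by the ortho-formyl bromide 6 (aryl–aryl coupling is enforced by the ortho benzyloxy group), norbornene extrusion and ipso Suzuki–Miyaura coupling with 12 place rings A and E on adjacent carbons of ring C in one pot while the aryl chlorides stay inert.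

**Step 10**
Reactants: 13 4-(benzyloxy)-3-[2-(benzyloxy)-5-formylphenyl]-2-{5-[6-(benzyloxy)-3-chloro-2-formylphenyl]-2-formyl-4-methoxyphenyl}-5-chlorobenzaldehyde
Product: 15 tris-O-benzyl (Z)-stilbene macrocycle (target skeleton with cis CH=CH in the D–E bridge), via phenanthrene dialdehyde 14 (not isolated)
Conditions: TiCl4, Zn dust, pyridine, THF, reflux; 13 added by syringe pump over 24 h (final 1 mM)
Reagents that add atoms: none
Why: Twofold McMurry reductive carbonyl coupling: the two formyl groups flanking the A–C biaryl bond are pre-organised for a six-membered closure and give aromatic ring B, after which the ring D and ring E aldehydes can only pair with each other under high dilution and close the 12-membered ring, whose size enforces the Z alkene, while every crossed pairing would need a strained 8- or 9-membered cyclophane.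

**Step 11**
Reactants: 15 tris-O-benzyl (Z)-stilbene macrocycle
Product: 17 CNP0310669.0 (target), via tris-O-benzyl ether of the target 16 (not isolated)
Conditions: H2 (1 atm), 5% Pd/C, EtOAc, rt, stopped after uptake of 4 equiv H2
Reagents that add atoms: none
Why: Heterogeneous catalytic hydrogenation saturates the strained cis-stilbene bridge and then hydrogenolyses the three benzyl ethers, and neutral base-free conditions at 1 atm keep the aryl chlorides, the methyl ether and the phenanthrene intact; no stereocentre is formed.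

**Compound list**
1 | 2-bromo-3-hydroxybenzaldehyde | O=Cc1cccc(O)c1Br | starting material
2 | 2-bromo-6-chloro-3-hydroxybenzaldehyde | O=Cc1c(Cl)ccc(O)c1Br | intermediate
3 | 3-(benzyloxy)-2-bromo-6-chlorobenzaldehyde | O=Cc1c(Cl)ccc(OCc2ccccc2)c1Br | intermediate
4 | (4-formyl-2-methoxyphenyl)boronic acid | COc1cc(C=O)ccc1B(O)O | starting material
5 | 6-(benzyloxy)-3-chloro-2'-methoxy-[1,1'-biphenyl]-2,4'-dicarbaldehyde | O=Cc1c(Cl)ccc(OCc2ccccc2)c1-c1ccc(C=O)cc1OC | intermediate
6 | 6-(benzyloxy)-5'-bromo-3-chloro-2'-methoxy-[1,1'-biphenyl]-2,4'-dicarbaldehyde | O=Cc1c(Cl)ccc(OCc2ccccc2)c1-c1cc(Br)c(C=O)cc1OC | intermediate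
7 | 3-chloro-4-hydroxybenzaldehyde | O=Cc1ccc(O)c(Cl)c1 | starting material
8 | 3-chloro-4-hydroxy-5-iodobenzaldehyde | O=Cc1cc(Cl)c(O)c(I)c1 | intermediate
9 | 4-(benzyloxy)-3-chloro-5-iodobenzaldehyde | O=Cc1cc(Cl)c(OCc2ccccc2)c(I)c1 | intermediate
10 | 3-bromo-4-hydroxybenzaldehyde | O=Cc1ccc(O)c(Br)c1 | starting material
11 | 4-(benzyloxy)-3-bromobenzaldehyde | O=Cc1ccc(OCc2ccccc2)c(Br)c1 | intermediate
12 | 4-(benzyloxy)-3-(4,4,5,5-tetramethyl-1,3,2-dioxaborolan-2-yl)benzaldehyde | O=Cc1ccc(OCc2ccccc2)c(B2OC(C)(C)C(C)(C)O2)c1 | intermediate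
13 | 4-(benzyloxy)-3-[2-(benzyloxy)-5-formylphenyl]-2-{5-[6-(benzyloxy)-3-chloro-2-formylphenyl]-2-formyl-4-methoxyphenyl}-5-chlorobenzaldehyde (E–C–A–D tetra-aldehyde) | O=Cc1cc(Cl)c(OCc2ccccc2)c(-c2cc(C=O)ccc2OCc2ccccc2)c1-c1cc(-c2c(OCc3ccccc3)ccc(Cl)c2C=O)c(OC)cc1C=O | intermediate
14 | 4-(benzyloxy)-3-{3-(benzyloxy)-6-[6-(benzyloxy)-3-chloro-2-formylphenyl]-2-chloro-7-methoxyphenanthren-4-yl}benzaldehyde (phenanthrene dialdehyde) | COc1cc2ccc3cc(Cl)c(OCc4ccccc4)c(-c4cc(C=O)ccc4OCc4ccccc4)c3c2cc1-c1c(OCc2ccccc2)ccc(Cl)c1C=O | intermediate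
15 | tris-O-benzyl (Z)-stilbene macrocycle: target skeleton with benzyl ethers on the three phenols and a cis CH=CH in place of the CH2CH2 bridge between rings D and E | COc1cc2ccc3cc(Cl)c(OCc5ccccc5)c4c3c2cc1-c1c(OCc5ccccc5)ccc(Cl)c1/C=C\c1ccc(OCc5ccccc5)c-4c1 | intermediate
16 | tris-O-benzyl ether of the target (CH2CH2 bridge, benzyl ethers on the three phenols) | COc1cc2ccc3cc(Cl)c(OCc5ccccc5)c4c3c2cc1-c1c(OCc5ccccc5)ccc(Cl)c1CCc1ccc(OCc5ccccc5)c-4c1 | intermediate
17 | CNP0310669.0 | COc1cc2ccc3cc(Cl)c(O)c4c3c2cc1-c1c(O)ccc(Cl)c1CCc1ccc(O)c-4c1 | target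

**Totals**
Total step count: 11.
Longest linear sequence: 7 steps (steps 1, 2, 3, 4, 9, 10, 11).

**Three steps most likely to fail**

Step 9. The C–H to be arylated is flanked by the formyl group. Bromide 6 could also undergo a direct Suzuki coupling with 12, and the ipso aryl-palladium could add to the neighbouring formyl group (fluorenol formation). The fallback sets out from 12 and 6 and comes back at 13. It makes the two aryl–aryl bonds by two ordinary Suzuki couplings on a ring C block that carries both halogens from the start. Purchased 2-bromo-4-hydroxybenzaldehyde F1 is chlorinated with NCS at the free position ortho to OH to give 2-bromo-5-chloro-4-hydroxybenzaldehyde F2. Iodination with NIS at the last ortho position gives 2-bromo-5-chloro-4-hydroxy-3-iodobenzaldehyde F3, and benzylation (BnBr, K2CO3) gives 4-(benzyloxy)-2-bromo-5-chloro-3-iodobenzaldehyde F4. Suzuki coupling of F4 with 12 at the iodide (Pd(PPh3)4, K2CO3, DME–H2O, 60 °C) gives 4-(benzyloxy)-3-[2-(benzyloxy)-5-formylphenyl]-2-bromo-5-chlorobenzaldehyde F5. Bromide 6 is borylated (B2pin2, PdCl2(dppf), KOAc) to 6-(benzyloxy)-3-chloro-2'-methoxy-5'-(4,4,5,5-tetramethyl-1,3,2-dioxaborolan-2-yl)-[1,1'-biphenyl]-2,4'-dicarbaldehyde F6. F5 and F6 are then joined at the hindered bromide (Pd(OAc)2, SPhos, K3PO4, toluene–H2O, 100 °C) to give 13.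

Step 10. Intermolecular coupling can outrun the 12-membered closure, the second coupling may stop at the pinacol, and low-valent titanium may attack C–Cl. The fallback sets out from 13 and comes back at 15. It replaces reductive carbonyl coupling by olefin metathesis. Fourfold Wittig methylenation (Ph3P=CH2 from Ph3PCH3Br and KOtBu, THF) gives the tetra-styrene 4-(benzyloxy)-3-[2-(benzyloxy)-5-vinylphenyl]-2-{5-[6-(benzyloxy)-3-chloro-2-vinylphenyl]-4-methoxy-2-vinylphenyl}-5-chlorostyrene F7. Twofold ring-closing metathesis (second-generation Grubbs catalyst RuCl2(=CHPh)(PCy3)(H2IMes), toluene, 80 °C, 1 mM) closes ring B from the 2,2'-divinylbiaryl and then the macrocyclic cis alkene, giving 15.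

Step 11. Pd/C may hydrodechlorinate the chlorophenol rings once the phenols are free, or begin to reduce the phenanthrene 9,10-bond. The fallback sets out from 15 and comes back at 17. The bridge alkene is reduced with diimide (TsNHNH2, NaOAc, DME–H2O, reflux), which cannot touch C–Cl, and 16 is isolated. The benzyl ethers are then cleaved with a Lewis acid (BCl3, pentamethylbenzene, CH2Cl2, −78 °C), which spares the aryl methyl ether and the chlorides, giving 17.

**Further compounds**
F1 | step 9 | 2-bromo-4-hydroxybenzaldehyde (purchased) | O=Cc1ccc(O)cc1Br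
F2 | step 9 | 2-bromo-5-chloro-4-hydroxybenzaldehyde | O=Cc1cc(Cl)c(O)cc1Br
F3 | step 9 | 2-bromo-5-chloro-4-hydroxy-3-iodobenzaldehyde | O=Cc1cc(Cl)c(O)c(I)c1Br
F4 | step 9 | 4-(benzyloxy)-2-bromo-5-chloro-3-iodobenzaldehyde | O=Cc1cc(Cl)c(OCc2ccccc2)c(I)c1Br
F5 | step 9 | 4-(benzyloxy)-3-[2-(benzyloxy)-5-formylphenyl]-2-bromo-5-chlorobenzaldehyde | O=Cc1cc(Cl)c(OCc2ccccc2)c(-c2cc(C=O)ccc2OCc2ccccc2)c1Br
F6 | step 9 | 6-(benzyloxy)-3-chloro-2'-methoxy-5'-(4,4,5,5-tetramethyl-1,3,2-dioxaborolan-2-yl)-[1,1'-biphenyl]-2,4'-dicarbaldehyde | O=Cc1c(Cl)ccc(OCc2ccccc2)c1-c1cc(B2OC(C)(C)C(C)(C)O2)c(C=O)cc1OC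
F7 | step 10 | 4-(benzyloxy)-3-[2-(benzyloxy)-5-vinylphenyl]-2-{5-[6-(benzyloxy)-3-chloro-2-vinylphenyl]-4-methoxy-2-vinylphenyl}-5-chlorostyrene | C=Cc1cc(Cl)c(OCc2ccccc2)c(-c2cc(C=C)ccc2OCc2ccccc2)c1-c1cc(-c2c(OCc3ccccc3)ccc(Cl)c2C=C)c(OC)cc1C=C
F0 | step 11 | none | none
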